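Ring atoms are numbered C1–C6, with C7 the exocyclic CH2 on C1; the same atom labels are used for the open-chain precursors. Compound numbers 1–23 are those of the steps and the compound list.

## Analysis of the target

The target 23 is a cyclohex-3-ene in which four ring carbons are oxygenated stereocentres. C1 is a quaternary carbinol carrying C7 as a CH2OBz group, C2 and C5 are allylic secondary benzoates on either side of C3=C4, and C6 is a free secondary alcohol. The configurations are C1 (S), C2 (R), C5 (R) and C6 (S), which places the oxygens on C1, C2 and C6 on one face and the C5 benzoate on the other (1,2-cis, 1,6-cis, 5,6-trans). Five oxygens must be told apart: O2, O5 and O7 end as benzoates, while the cis-vicinal pair O1/O6 stays free. The benzoates next to free hydroxyls can migrate under base, the two allylic esters can ionise or transpose, and any ring ketone with a β-oxygen can eliminate. The main difficulty is the quaternary centre C1, which must be set relative to both neighbours, together with placing the one alkene exactly between the two allylic esters. The strategy rests on the C1/C2 pair: with C2 as a ketone, the C1 tertiary alcohol is part of an α-ketol, whose C1–C2 bond can be made by adding a C2 acyl anion equivalent to a C1 ketone. That C2 carbonyl then serves to introduce C3=C4 and the C2 carbinol, the trans C5/C6 diol maps onto the tartrate-derived diester 1, and the free cis O1/O6 pair maps onto one acetonide.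

## Retrosynthetic reasoning

**23 ⇒ 22.** The free O1/O6 diol is traced back to its isopropylidene ketal 22. These are the only free hydroxyls in 23 and they are cis-vicinal, so one ketal separates them from the three acylated oxygens. The forward step is an acid hydrolysis that cuts the two ketal C–O bonds, under which benzoates do not migrate.

**22 ⇒ 21 + 17, and 21 ⇒ 20.** The O2–acyl bond is cut to give allylic alcohol 21, and its C2–H bond is traced to a 1,2-reduction of enone 20. The forward reduction must deliver hydride to the face of C2 opposite the C1–O bond, so that O2 ends cis to O1.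

**20 ⇒ 19 ⇒ 18.** The C3=C4 double bond is removed by retro-dehydrogenation through silyl enol ether 19. Because C1 is quaternary, the C2 ketone of 18 can enolise only toward C3, so the alkene position is not a selectivity question.

**18 ⇒ 16 + 17 ⇒ 15.** The benzoates on O5 and O7 are cut back to diol 16, which takes two equivalents of 17 in the forward sense, and O7 returns to its PMB ether in 15. Doing this before the alkene exists keeps the oxidative PMB removal away from allylic alcohols.

**15 ⇒ 14.** The acetonide is moved back from O1/O6 to O5/O6. The trans-5,6 acetonide is what the chiral pool supplies and what the ring closure needs; the cis-1,6 acetonide is what the endgame needs, and a cis-fused dioxolane is the more stable one.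

**14 ⇒ 13 (key disconnection).** The C1–C2 bond is cut. It is the only ring bond whose cleavage removes the quaternary stereocentre, opens the ring to an unbranched chain and leaves only the trans C5/C6 diol. Cutting C1–C6 would require two adjacent stereocentres to be set at once, and aldol-type cuts elsewhere would place a carbonyl β to ring oxygens. The forward reaction must make the C2 aldehyde of 13 nucleophilic in the presence of the ketone and add it to one face of that ketone.

**13 ⇒ 11.** The C2 aldehyde is masked as the terminal alkene of 11, whose extra carbon is lost on oxidative cleavage. No aldehyde then has to survive organometallic chemistry.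

**11 ⇒ 6 + 9.** The C1–C7 bond is cut between the acyl carbon of Weinreb amide 6 and the alkoxymethyl carbon of stannane 9, used as lithium reagent 10. C7 arrives already oxygenated and protected; 9 is made from 7 and 8.

**6 ⇒ 5 ⇒ 3 + 4.** The amide goes back to methyl ester 5, and the C3–C4 bond is cut between the iodomethyl carbon of 3 and the allyl group of 4. A radical allylation is needed because an ester is present and the iodide has a β-oxygen.

**3 ⇒ 2 ⇒ 1.** Iodide 3 comes from alcohol 2, and 2 from the C2-symmetric diester 1 by reduction of one ester. Symmetry makes the two esters equivalent, so the only task is to stop after one reduction.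

## Alternatives that were turned down

**Alternative 1:** The C2–O bond is disconnected and the carbocycle is traced to an achiral para-quinol made by dearomatising a phenol. In the forward step a chiral Brønsted acid such as (R)-3,3'-bis(2,4,6-triisopropylphenyl)-1,1'-binaphthyl-2,2'-diyl hydrogen phosphate lets the C1 hydroxyl form a hemiacetal with a small aldehyde tether and add to one of the two enantiotopic enone arms. The product is the cis-fused ethylidene acetal A1.
- For: the ring, the quaternary C1 and the C7 benzoate arrive in very few operations, and the tether enforces the C1–O/C2–O cis relationship that the target needs. On both points it is stronger than the chosen route.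
- Against: A1 has its carbonyl at C4 and its alkene at C5=C6, whereas the target needs oxygens at C5 and C6 (trans to each other, O6 cis to O1) and the alkene at C3=C4. Two more stereocentres must be set on the enone, and the C4 carbonyl must then become the C3=C4 alkene regioselectively. The C2 oxygen is β to that carbonyl, so retro-oxa-Michael opening is a standing risk. The acetal blocks O1/O2 although the target needs O1 free and O2 acylated, and the absolute configuration is only as good as the catalyst.
- Comparison: the chosen route is longer to the ring, but it takes C5/C6 from the chiral pool, and its cyclisation product 14 has the carbonyl at C2, where dehydrogenation and reduction are regiochemically unambiguous.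

**Alternative 2:** The C2–C3 bond is disconnected by an aldol reaction. A branched hex-5-enopyranoside of the manno series is opened by Hg(OCOCF3)2 (divalent mercury) in aqueous acetone to a keto-aldehyde that closes to the β-hydroxycyclohexanone A2.
- For: this carbocyclisation is one of the best-precedented routes to oxygenated cyclohexanones, and the sugar supplies C5, C6 and, after branching, C1 on a rigid ring. A2 already carries the C5 and C7 benzoates and the O1/O6 acetonide. On precedent for ring closure and supply of stereocentres it is at least as strong as the chosen route.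
- Against: making the branched sugar with its tertiary carbinol and the enol ether is a long, protecting-group-heavy preamble, and it uses mercury. In A2 the ketone is at C4 with the hydroxyl at C2, a β-hydroxy ketone that dehydrates toward C2=C3. The target needs C3=C4 with O2 retained, so the ketone must be turned into an alkene toward C3 against enolisation toward the α-acyloxy C5 and loss of O2 or O6. The C2 configuration from the aldol is not reliably controlled.
- Comparison: the chosen route reaches its cyclisation substrate 13 in fewer operations from 1, avoids mercury, and has a ketone flanked by a quaternary carbon that can enolise in one direction only.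

**Alternative 3:** The C1–C6 bond is disconnected. SmI2 (divalent samarium) couples the C1 ketone and the C6 aldehyde of an acyclic (Z)-alkenyl keto-aldehyde to the cis-1,6-diol A3.
- For: the cis O1/O6 diol comes directly from the metal-bridged coupling, and the alkene and all five oxygens are in place. Only protecting-group work remains after A3 (ketal on the diol, three PMB ethers off, three benzoates on, ketal off). On endgame economy it is clearly stronger than the chosen route.
- Against: the open-chain substrate needs two separated carbinol centres (C2, C5) across a (Z)-alkene. Both carbonyls are α-alkoxy and β,γ-unsaturated, so they are prone to epimerisation and conjugation. Under the reductant, either ketyl can expel its α-oxygen and the allylic C–O bonds can eliminate. The coupling must also place O6 anti to O5 but O1 syn to O2, and the usual anti preference cannot satisfy both.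
- Comparison: the chosen route spends more steps after ring closure, but each stereocentre is set in a separate event, and the cyclisation substrate 13 has no eliminable allylic oxygen.

Key step: step 8

## Route

Assumption: of the two commercial antipodes of the triazolium salt used in step 8, (5aS,10bR)-2-(pentafluorophenyl)-5a,10b-dihydro-4H,6H-indeno[2,1-b][1,2,4]triazolo[4,3-d][1,4]oxazin-2-ium tetrafluoroborate is taken as the one whose facial preference matches that of the substrate; if the pairing is mismatched, the (5aR,10bS) antipode is used under the same conditions.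

Step 1
Reactants: 1 dimethyl (4S,5S)-2,2-dimethyl-1,3-dioxolane-4,5-dicarboxylate (dimethyl 2,3-O-isopropylidene-D-tartrate)
Product: 2 methyl (4S,5R)-5-(hydroxymethyl)-2,2-dimethyl-1,3-dioxolane-4-carboxylate
Conditions: NaBH4 (0.6 equiv), MeOH, 0 °C to rt
Reagents that add atoms: none
Why: Borohydride reduction of an α-alkoxy-activated ester; 1 is C2-symmetric, so either ester gives the same mono-alcohol, and a substoichiometric hydride charge keeps the doubly reduced diol a separable by-product. The ring stereocentres are untouched (the C5 descriptor changes only through priorities).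

Step 2
Reactants: 2 methyl (4S,5R)-5-(hydroxymethyl)-2,2-dimethyl-1,3-dioxolane-4-carboxylate
Product: 3 methyl (4S,5S)-5-(iodomethyl)-2,2-dimethyl-1,3-dioxolane-4-carboxylate
Conditions: I2, PPh3, imidazole, CH2Cl2, 0 °C to rt
Reagents that add atoms: iodine, II
Why: Appel-type iodination of a primary alcohol through its alkoxyphosphonium ion; the neutral conditions leave the ester and the acetonide intact.

Step 3
Reactants: 3 methyl (4S,5S)-5-(iodomethyl)-2,2-dimethyl-1,3-dioxolane-4-carboxylate; 4 allyltributylstannane
Product: 5 methyl (4S,5R)-5-(but-3-en-1-yl)-2,2-dimethyl-1,3-dioxolane-4-carboxylate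
Conditions: 4 (2.5 equiv), azobisisobutyronitrile (0.2 equiv), benzene, 80 °C
Reagents that add atoms: none
Why: Keck radical allylation: the stannyl radical abstracts iodine, the primary radical adds to the allylstannane and β-scission regenerates the chain carrier, forming the C3–C4 bond. A radical is used because the ester would not survive an allylmetal nucleophile and a β-alkoxy radical, unlike a β-alkoxy organometallic, does not eliminate.

Step 4
Reactants: 5 methyl (4S,5R)-5-(but-3-en-1-yl)-2,2-dimethyl-1,3-dioxolane-4-carboxylate
Product: 6 (4S,5R)-5-(but-3-en-1-yl)-N-methoxy-N,2,2-trimethyl-1,3-dioxolane-4-carboxamide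
Conditions: MeNHOMe·HCl, i-PrMgCl, THF, −20 to 0 °C
Reagents that add atoms: N,O-dimethylhydroxylamine hydrochloride, CNOC.Cl
Why: Weinreb amide formation by aminolysis of the methyl ester with the magnesium amide; the low temperature and the favoured trans-dioxolane protect the α-centre from epimerisation.

Step 5
Reactants: 7 4-methoxybenzyl alcohol; 8 tributyl(iodomethyl)stannane
Product: 9 tributyl{[(4-methoxybenzyl)oxy]methyl}stannane
Conditions: NaH, THF–DMF, 0 °C to rt
Reagents that add atoms: none
Why: Williamson etherification; the alkoxide displaces iodide at the unhindered α-stannyl carbon.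

Step 6
Reactants: 9 tributyl{[(4-methoxybenzyl)oxy]methyl}stannane; 6 (4S,5R)-5-(but-3-en-1-yl)-N-methoxy-N,2,2-trimethyl-1,3-dioxolane-4-carboxamide
Product: 11 1-[(4S,5R)-5-(but-3-en-1-yl)-2,2-dimethyl-1,3-dioxolan-4-yl]-2-[(4-methoxybenzyl)oxy]ethan-1-one, via [(4-methoxybenzyl)oxy]methyllithium 10 (not isolated)
Conditions: n-BuLi, THF, −78 °C; then 6, −78 °C; aq NH4Cl
Reagents that add atoms: none
Why: Tin–lithium exchange gives the α-alkoxy organolithium, which adds once to the Weinreb amide because the chelated tetrahedral intermediate persists until the quench (Weinreb ketone synthesis). This forms the C1–C7 bond with C7 already protected.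

Step 7
Reactants: 11 1-[(4S,5R)-5-(but-3-en-1-yl)-2,2-dimethyl-1,3-dioxolan-4-yl]-2-[(4-methoxybenzyl)oxy]ethan-1-one
Product: 13 3-[(4R,5S)-5-{[(4-methoxybenzyl)oxy]acetyl}-2,2-dimethyl-1,3-dioxolan-4-yl]propanal, via terminal 1,2-diol 12 (not isolated)
Conditions: OsO4 (2 mol %), NaIO4, 2,6-lutidine, dioxane–H2O, rt
Reagents that add atoms: osmium tetroxide, O=[Os](=O)(=O)=O; sodium periodate, [Na+].[O-]I(=O)(=O)=O; water, O
Why: Lemieux–Johnson cleavage: catalytic dihydroxylation of the terminal alkene and periodate scission of the diol give the C2 aldehyde. It is preferred to ozonolysis because the electron-rich PMB ether is left alone.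

Step 8
Reactants: 13 3-[(4R,5S)-5-{[(4-methoxybenzyl)oxy]acetyl}-2,2-dimethyl-1,3-dioxolan-4-yl]propanal
Product: 14 (3aS,4S,7aR)-4-hydroxy-4-{[(4-methoxybenzyl)oxy]methyl}-2,2-dimethyltetrahydro-1,3-benzodioxol-5(4H)-one (C2 ketone, C1 (S) carbinol bearing CH2OPMB, trans-5,6-acetonide)
Conditions: (5aS,10bR)-2-(pentafluorophenyl)-5a,10b-dihydro-4H,6H-indeno[2,1-b][1,2,4]triazolo[4,3-d][1,4]oxazin-2-ium tetrafluoroborate (15 mol %), Et3N (1 equiv), toluene (high dilution), rt
Reagents that add atoms: none
Why: The triazolylidene freed by Et3N adds to the C2 aldehyde and proton transfer gives the Breslow enaminol, an acyl anion equivalent, which attacks the C1 ketone; collapse of the adduct releases the carbene and α-hydroxy ketone 14. The closest known reaction type is the triazolium-catalysed intramolecular crossed aldehyde–ketone benzoin of aliphatic and sugar-derived keto-aldehydes to cyclic α-ketols with a quaternary carbinol. The six-membered ring closes in the 6-exo-trig mode by formation of the C1–C2 bond. The one new stereocentre, C1, is controlled by the C6 stereocentre together with the catalyst: in the chair-like, trans-fused transition state the dioxolane is diequatorial, the CH2OPMB group equatorial and the ketone oxygen axial, so the forming bond is antiperiplanar to the C6–O bond (polar Felkin–Anh arrangement) and the new hydroxyl ends cis to O6, giving C1 (S). The aminoindanol wall of the catalyst shields one face of the enaminol and, in the matched pairing, reinforces this preference. The step needs the carbene to engage the aldehyde and not the ketone, cyclisation to outrun intermolecular homo-benzoin (dilution), and aldol closure or C6 epimerisation to be avoided (weak amine base with an acidic N-pentafluorophenyl triazolium). The aldehyde has no α- or β-leaving group, so no internal redox path is open to the Breslow intermediate, and the ketone is activated by its two α-oxygens.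

Step 9
Reactants: 14 (3aS,4S,7aR)-4-hydroxy-4-{[(4-methoxybenzyl)oxy]methyl}-2,2-dimethyltetrahydro-1,3-benzodioxol-5(4H)-one
Product: 15 (3aS,7R,7aS)-7-hydroxy-3a-{[(4-methoxybenzyl)oxy]methyl}-2,2-dimethyltetrahydro-1,3-benzodioxol-4(3aH)-one (cis-1,6-acetonide, free C5–OH, C2 ketone)
Conditions: camphor-10-sulfonic acid (10 mol %), acetone, rt
Reagents that add atoms: none
Why: Acid-catalysed ketal equilibration (acetonide migration): the strained trans-fused dioxolane opens to an oxocarbenium ion on O6, which is captured by the cis C1 hydroxyl to give the more stable cis-fused dioxolane. This frees O5 and masks exactly the two oxygens that stay free in the target; no stereocentre is touched.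

Step 10
Reactants: 15 (3aS,7R,7aS)-7-hydroxy-3a-{[(4-methoxybenzyl)oxy]methyl}-2,2-dimethyltetrahydro-1,3-benzodioxol-4(3aH)-one
Product: 16 (3aS,7R,7aS)-7-hydroxy-3a-(hydroxymethyl)-2,2-dimethyltetrahydro-1,3-benzodioxol-4(3aH)-one
Conditions: 2,3-dichloro-5,6-dicyano-1,4-benzoquinone (DDQ), CH2Cl2–pH 7 buffer, 0 °C to rt
Reagents that add atoms: none
Why: Oxidative PMB cleavage by hydride abstraction and hydrolysis of the resulting oxocarbenium ion. It is placed here because the molecule has no allylic alcohol yet and O1 is tied up in the ketal.

Step 11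
Reactants: 16 (3aS,7R,7aS)-7-hydroxy-3a-(hydroxymethyl)-2,2-dimethyltetrahydro-1,3-benzodioxol-4(3aH)-one; 17 benzoyl chloride
Product: 18 [(3aS,7R,7aS)-7-(benzoyloxy)-2,2-dimethyl-4-oxohexahydro-1,3-benzodioxol-3a-yl]methyl benzoate
Conditions: 17 (2.5 equiv), pyridine, 4-(dimethylamino)pyridine (cat.), CH2Cl2, 0 °C to rt
Reagents that add atoms: benzoyl chloride (second equivalent of 17), O=C(Cl)c1ccccc1
Why: Nucleophile-catalysed acylation of the primary O7 and the secondary O5 hydroxyls, each taking one equivalent of 17, installs two of the three final benzoates. The mild amine base avoids retro-aldol loss of C7 from the β-hydroxy ketone, and because C1 has no hydrogen the β-acyloxy ketone formed cannot eliminate.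

Step 12
Reactants: 18 [(3aS,7R,7aS)-7-(benzoyloxy)-2,2-dimethyl-4-oxohexahydro-1,3-benzodioxol-3a-yl]methyl benzoate
Product: 19 [(3aS,7R,7aS)-7-(benzoyloxy)-2,2-dimethyl-4-[(trimethylsilyl)oxy]-3a,6,7,7a-tetrahydro-1,3-benzodioxol-3a-yl]methyl benzoate
Conditions: Me3SiOTf, Et3N, CH2Cl2, 0 °C
Reagents that add atoms: trimethylsilyl trifluoromethanesulfonate, C[Si](C)(C)OS(=O)(=O)C(F)(F)F
Why: Soft enolisation to the silyl enol ether; C1 is quaternary, so only C3 can be deprotonated, and the amine-buffered conditions spare the benzoates and the ketal.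

Step 13
Reactants: 19 [(3aS,7R,7aS)-7-(benzoyloxy)-2,2-dimethyl-4-[(trimethylsilyl)oxy]-3a,6,7,7a-tetrahydro-1,3-benzodioxol-3a-yl]methyl benzoate
Product: 20 [(3aS,7R,7aS)-7-(benzoyloxy)-2,2-dimethyl-4-oxo-3a,4,7,7a-tetrahydro-1,3-benzodioxol-3a-yl]methyl benzoate
Conditions: Pd(OAc)2 (1.1 equiv), MeCN, rt
Reagents that add atoms: none
Why: Saegusa–Ito oxidation: the silyl enol ether gives a divalent palladium enolate at C3, and β-hydride elimination of a C4 hydrogen releases the enone and zerovalent palladium. The neutral conditions avoid base-induced loss of the γ-benzoate.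

Step 14
Reactants: 20 [(3aS,7R,7aS)-7-(benzoyloxy)-2,2-dimethyl-4-oxo-3a,4,7,7a-tetrahydro-1,3-benzodioxol-3a-yl]methyl benzoate
Product: 21 [(3aR,4R,7R,7aS)-7-(benzoyloxy)-4-hydroxy-2,2-dimethyl-3a,4,7,7a-tetrahydro-1,3-benzodioxol-3a-yl]methyl benzoate
Conditions: NaBH4, CeCl3·7H2O, MeOH, −78 °C
Reagents that add atoms: none
Why: Luche 1,2-reduction of the enone. In the favoured half-chair the C5 benzoate and the CH2OBz group are equatorial and the C1–O bond is axial (the other half-chair has them syn-diaxial), so hydride should enter axially, anti to the C1–O bond and away from the dioxolane. The new hydroxyl then lies cis to O1, which sets C2 (R).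

Step 15
Reactants: 21 [(3aR,4R,7R,7aS)-7-(benzoyloxy)-4-hydroxy-2,2-dimethyl-3a,4,7,7a-tetrahydro-1,3-benzodioxol-3a-yl]methyl benzoate; 17 benzoyl chloride
Product: 22 [(3aR,4R,7R,7aS)-4,7-bis(benzoyloxy)-2,2-dimethyl-3a,4,7,7a-tetrahydro-1,3-benzodioxol-3a-yl]methyl benzoate
Conditions: pyridine, 4-(dimethylamino)pyridine (cat.), CH2Cl2, rt
Reagents that add atoms: none
Why: Nucleophile-catalysed acylation of the hindered allylic C2 hydroxyl with retention; any prior drift of a benzoate from O7 to O2 would converge on the same tribenzoate.

Step 16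
Reactants: 22 [(3aR,4R,7R,7aS)-4,7-bis(benzoyloxy)-2,2-dimethyl-3a,4,7,7a-tetrahydro-1,3-benzodioxol-3a-yl]methyl benzoate
Product: 23 [(1S,2R,5R,6S)-2,5-bis(benzoyloxy)-1,6-dihydroxycyclohex-3-en-1-yl]methyl benzoate
Conditions: CF3CO2H–H2O (9:1), CH2Cl2, 0 °C to rt
Reagents that add atoms: none
Why: Acid hydrolysis of the isopropylidene ketal frees O1 and O6. Acid is chosen because benzoates migrate under base but not under these conditions, and the electron-poor allylic esters should not ionise; no stereocentre is touched.

## Compound list

1 | dimethyl (4S,5S)-2,2-dimethyl-1,3-dioxolane-4,5-dicarboxylate (dimethyl 2,3-O-isopropylidene-D-tartrate) | COC(=O)[C@H]1OC(C)(C)O[C@@H]1C(=O)OC | starting material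
2 | methyl (4S,5R)-5-(hydroxymethyl)-2,2-dimethyl-1,3-dioxolane-4-carboxylate | COC(=O)[C@H]1OC(C)(C)O[C@@H]1CO | intermediate
3 | methyl (4S,5S)-5-(iodomethyl)-2,2-dimethyl-1,3-dioxolane-4-carboxylate | COC(=O)[C@H]1OC(C)(C)O[C@@H]1CI | intermediate
4 | allyltributylstannane | C=CC[Sn](CCCC)(CCCC)CCCC | starting material
5 | methyl (4S,5R)-5-(but-3-en-1-yl)-2,2-dimethyl-1,3-dioxolane-4-carboxylate | COC(=O)[C@H]1OC(C)(C)O[C@@H]1CCC=C | intermediate
6 | (4S,5R)-5-(but-3-en-1-yl)-N-methoxy-N,2,2-trimethyl-1,3-dioxolane-4-carboxamide | CON(C)C(=O)[C@H]1OC(C)(C)O[C@@H]1CCC=C | intermediate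
7 | 4-methoxybenzyl alcohol | COc1ccc(CO)cc1 | starting material
8 | tributyl(iodomethyl)stannane | CCCC[Sn](CI)(CCCC)CCCC | starting material
9 | tributyl{[(4-methoxybenzyl)oxy]methyl}stannane | CCCC[Sn](COCc1ccc(OC)cc1)(CCCC)CCCC | intermediate
10 | [(4-methoxybenzyl)oxy]methyllithium | [Li]COCc1ccc(OC)cc1 | intermediate
11 | 1-[(4S,5R)-5-(but-3-en-1-yl)-2,2-dimethyl-1,3-dioxolan-4-yl]-2-[(4-methoxybenzyl)oxy]ethan-1-one | COc1ccc(COCC(=O)[C@H]2OC(C)(C)O[C@@H]2CCC=C)cc1 | intermediate
12 | 1-[(4S,5R)-5-(3,4-dihydroxybutyl)-2,2-dimethyl-1,3-dioxolan-4-yl]-2-[(4-methoxybenzyl)oxy]ethan-1-one (terminal 1,2-diol, both carbinol epimers) | COc1ccc(COCC(=O)[C@H]2OC(C)(C)O[C@@H]2CCC(O)CO)cc1 | intermediate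
13 | 3-[(4R,5S)-5-{[(4-methoxybenzyl)oxy]acetyl}-2,2-dimethyl-1,3-dioxolan-4-yl]propanal | COc1ccc(COCC(=O)[C@H]2OC(C)(C)O[C@@H]2CCC=O)cc1 | intermediate
14 | (3aS,4S,7aR)-4-hydroxy-4-{[(4-methoxybenzyl)oxy]methyl}-2,2-dimethyltetrahydro-1,3-benzodioxol-5(4H)-one | COc1ccc(COC[C@@]2(O)C(=O)CC[C@H]3OC(C)(C)O[C@H]23)cc1 | intermediate
15 | (3aS,7R,7aS)-7-hydroxy-3a-{[(4-methoxybenzyl)oxy]methyl}-2,2-dimethyltetrahydro-1,3-benzodioxol-4(3aH)-one | COc1ccc(COC[C@]23OC(C)(C)O[C@H]2[C@H](O)CCC3=O)cc1 | intermediate
16 | (3aS,7R,7aS)-7-hydroxy-3a-(hydroxymethyl)-2,2-dimethyltetrahydro-1,3-benzodioxol-4(3aH)-one | OC[C@]12OC(C)(C)O[C@H]1[C@H](O)CCC2=O | intermediate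
17 | benzoyl chloride | O=C(Cl)c1ccccc1 | starting material
18 | [(3aS,7R,7aS)-7-(benzoyloxy)-2,2-dimethyl-4-oxohexahydro-1,3-benzodioxol-3a-yl]methyl benzoate | O=C(OC[C@]12OC(C)(C)O[C@H]1[C@H](OC(=O)c3ccccc3)CCC2=O)c1ccccc1 | intermediate
19 | [(3aS,7R,7aS)-7-(benzoyloxy)-2,2-dimethyl-4-[(trimethylsilyl)oxy]-3a,6,7,7a-tetrahydro-1,3-benzodioxol-3a-yl]methyl benzoate | O=C(OC[C@]12OC(C)(C)O[C@H]1[C@H](OC(=O)c3ccccc3)CC=C2O[Si](C)(C)C)c1ccccc1 | intermediate
20 | [(3aS,7R,7aS)-7-(benzoyloxy)-2,2-dimethyl-4-oxo-3a,4,7,7a-tetrahydro-1,3-benzodioxol-3a-yl]methyl benzoate | O=C(OC[C@]12OC(C)(C)O[C@H]1[C@H](OC(=O)c3ccccc3)C=CC2=O)c1ccccc1 | intermediate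
21 | [(3aR,4R,7R,7aS)-7-(benzoyloxy)-4-hydroxy-2,2-dimethyl-3a,4,7,7a-tetrahydro-1,3-benzodioxol-3a-yl]methyl benzoate | O=C(OC[C@]12OC(C)(C)O[C@H]1[C@H](OC(=O)c3ccccc3)C=C[C@H]2O)c1ccccc1 | intermediate
22 | [(3aR,4R,7R,7aS)-4,7-bis(benzoyloxy)-2,2-dimethyl-3a,4,7,7a-tetrahydro-1,3-benzodioxol-3a-yl]methyl benzoate | O=C(OC[C@]12OC(C)(C)O[C@H]1[C@H](OC(=O)c3ccccc3)C=C[C@H]2OC(=O)c2ccccc2)c1ccccc1 | intermediate
23 | [(1S,2R,5R,6S)-2,5-bis(benzoyloxy)-1,6-dihydroxycyclohex-3-en-1-yl]methyl benzoate | O=C(OC[C@@]1(O)[C@H](OC(=O)c2ccccc2)C=C[C@@H](OC(=O)c2ccccc2)[C@@H]1O)c1ccccc1 | target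

## Step count and least certain steps

Total step count: 16. Longest linear sequence: 15 steps (steps 1–4 and 6–16, from 1 to 23); step 5 is a one-step side branch.

**Step 8 (key step).** Poor facial discrimination at the C1 ketone is the main danger: the hydrogen-bonded transition state may prefer the ketone oxygen equatorial, which would give the C1 epimer. Amine-mediated aldol closure of the C3 enolate onto C1, or epimerisation at C6, could also intervene before the carbene acts. Fallback: setting out from 13, SmI2 (divalent samarium) in THF–t-BuOH at −78 °C would close the same C1–C2 bond reductively by ketyl–carbonyl (pinacol) coupling. The aldehyde is reduced first and has no α-oxygen, so its ketyl should add to the samarium-bound ketone before any α-oxygen can be lost. The samarium-bridged chair that keeps CH2OPMB equatorial should give the all-cis diol (3aS,4R,5R,7aR)-4-{[(4-methoxybenzyl)oxy]methyl}-2,2-dimethylhexahydro-1,3-benzodioxole-4,5-diol F1. Oxidation of its secondary C2 hydroxyl with SO3·pyridine, DMSO and Et3N would rejoin the route at 14.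

**Step 3.** The radical chain may be short, because primary alkyl radicals add slowly to the allylstannane; simple reduction of the iodide or stalled conversion would follow. Fallback: setting out from 2, oxidation (SO3·pyridine, DMSO, Et3N) would give methyl (4S,5S)-5-formyl-2,2-dimethyl-1,3-dioxolane-4-carboxylate F2. Zinc-mediated Barbier allylation (allyl bromide, Zn, THF–aq NH4Cl) would give methyl (4S,5R)-5-(1-hydroxybut-3-en-1-yl)-2,2-dimethyl-1,3-dioxolane-4-carboxylate F3 as both carbinol epimers. Reaction with 1,1'-thiocarbonyldiimidazole would give methyl (4S,5R)-5-[1-(1H-imidazole-1-carbothioyloxy)but-3-en-1-yl]-2,2-dimethyl-1,3-dioxolane-4-carboxylate F4, and Barton–McCombie deoxygenation (Bu3SnH, azobisisobutyronitrile, toluene, 110 °C) would rejoin the route at 5.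

**Step 9.** The ketal equilibration may stop at a mixture, lose the acetonide altogether, or be accompanied by acid-induced α-ketol rearrangement on long exposure. Fallback: setting out from 14, 80% aqueous AcOH at 40 °C would remove the trans-acetonide to give (2S,3S,4R)-2,3,4-trihydroxy-2-{[(4-methoxybenzyl)oxy]methyl}cyclohexan-1-one F5. Kinetic ketalisation with 2-methoxypropene and pyridinium p-toluenesulfonate in DMF at 0 °C should favour the cis C1/C6 pair, since closure across the trans C5/C6 pair would only rebuild the strained trans-fused ketal, and would rejoin the route at 15.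

**Step 13.** Protodesilylation back to 18 may compete with palladation, or the dehydrogenation may stall on this hindered, electron-poor enol ether. Fallback: setting out from 19, PhSeCl in CH2Cl2 at −78 °C would give [(3aS,7R,7aS)-7-(benzoyloxy)-2,2-dimethyl-4-oxo-5-(phenylselanyl)hexahydro-1,3-benzodioxol-3a-yl]methyl benzoate F6. H2O2–pyridine would oxidise it to [(3aS,7R,7aS)-5-(benzeneseleninyl)-7-(benzoyloxy)-2,2-dimethyl-4-oxohexahydro-1,3-benzodioxol-3a-yl]methyl benzoate F7, whose syn-elimination toward C4 would rejoin the route at 20.

**Step 14.** Hydride may arrive from the dioxolane face if the half-chair preference is weaker than argued, and some conjugate reduction is possible. Fallback: setting out from 20, reduction from that face would give the C2 epimer [(3aR,4S,7R,7aS)-7-(benzoyloxy)-4-hydroxy-2,2-dimethyl-3a,4,7,7a-tetrahydro-1,3-benzodioxol-3a-yl]methyl benzoate F8. A Mitsunobu reaction with benzoic acid (PPh3, diisopropyl azodicarboxylate, toluene) would invert C2 while installing the benzoate, rejoining the route at 22 and making step 15 unnecessary.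

## Further compounds

F1 | step 8 | (3aS,4R,5R,7aR)-4-{[(4-methoxybenzyl)oxy]methyl}-2,2-dimethylhexahydro-1,3-benzodioxole-4,5-diol | COc1ccc(COC[C@@]2(O)[C@H](O)CC[C@H]3OC(C)(C)O[C@H]23)cc1
F2 | step 3 | methyl (4S,5S)-5-formyl-2,2-dimethyl-1,3-dioxolane-4-carboxylate | COC(=O)[C@H]1OC(C)(C)O[C@@H]1C=O
F3 | step 3 | methyl (4S,5R)-5-(1-hydroxybut-3-en-1-yl)-2,2-dimethyl-1,3-dioxolane-4-carboxylate (both carbinol epimers) | COC(=O)[C@H]1OC(C)(C)O[C@@H]1C(O)CC=C
F4 | step 3 | methyl (4S,5R)-5-[1-(1H-imidazole-1-carbothioyloxy)but-3-en-1-yl]-2,2-dimethyl-1,3-dioxolane-4-carboxylate (both side-chain epimers) | COC(=O)[C@H]1OC(C)(C)O[C@@H]1C(CC=C)OC(=S)n1ccnc1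
F5 | step 9 | (2S,3S,4R)-2,3,4-trihydroxy-2-{[(4-methoxybenzyl)oxy]methyl}cyclohexan-1-one | COc1ccc(COC[C@@]2(O)C(=O)CC[C@@H](O)[C@@H]2O)cc1
F6 | step 13 | [(3aS,7R,7aS)-7-(benzoyloxy)-2,2-dimethyl-4-oxo-5-(phenylselanyl)hexahydro-1,3-benzodioxol-3a-yl]methyl benzoate (both C5 epimers) | O=C(OC[C@]12OC(C)(C)O[C@H]1[C@H](OC(=O)c3ccccc3)CC([Se]c3ccccc3)C2=O)c1ccccc1
F7 | step 13 | [(3aS,7R,7aS)-5-(benzeneseleninyl)-7-(benzoyloxy)-2,2-dimethyl-4-oxohexahydro-1,3-benzodioxol-3a-yl]methyl benzoate | O=C(OC[C@]12OC(C)(C)O[C@H]1[C@H](OC(=O)c3ccccc3)CC([Se](=O)c3ccccc3)C2=O)c1ccccc1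
F8 | step 14 | [(3aR,4S,7R,7aS)-7-(benzoyloxy)-4-hydroxy-2,2-dimethyl-3a,4,7,7a-tetrahydro-1,3-benzodioxol-3a-yl]methyl benzoate | O=C(OC[C@]12OC(C)(C)O[C@H]1[C@H](OC(=O)c3ccccc3)C=C[C@@H]2O)c1ccccc1
A1 | alternative 1 | (2-methyl-6-oxo-3a,6,7,7a-tetrahydro-1,3-benzodioxol-3a-yl)methyl benzoate, cis-fused ethylidene acetal across O1/O2 | O=C(OC[C@@]12O[C@@H](C)O[C@@H]1CC(=O)C=C2)c1ccccc1
A2 | alternative 2 | [7-(benzoyloxy)-4-hydroxy-2,2-dimethyl-6-oxohexahydro-1,3-benzodioxol-3a-yl]methyl benzoate, C4 ketone with O1/O6 acetonide | O=C(OC[C@]12OC(C)(C)O[C@H]1[C@H](OC(=O)c1ccccc1)C(=O)C[C@H]2O)c1ccccc1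
A3 | alternative 3 | 2,5-bis[(4-methoxybenzyl)oxy]-1-{[(4-methoxybenzyl)oxy]methyl}cyclohex-3-ene-1,6-diol (route numbering, configuration as in 23) | COc1ccc(COC[C@@]2(O)[C@H](OCc3ccc(OC)cc3)C=C[C@@H](OCc3ccc(OC)cc3)[C@@H]2O)cc1
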